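Everything rests on opening ring C, the pyran-4-one, at C4–C4a and O1–C2. That exposes the enol-like C4a=C8a–O1 unit, present three times over in phloroglucinol (ring A), as a C,O-dinucleophile. It also exposes C4–C3(OMe)–C2(aryl) as the 1,3-dielectrophile of an α-methoxy aroylacetate. A single acid-free thermal condensation forges both bonds and closes ring C with the 3-methoxy group and ring B already installed. It leaves a chelated 5-OH and a free 7-OH that can be told apart later. The precursor is racemic ethyl 2-methoxy-3-oxo-3-arylpropanoate carrying a heat-tolerant 4-benzyloxy group; the heat-sensitive prenyl ether goes on last.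

Key step: step 3

Remark on stereochemistry: the target has no stereocentre and its only acyclic C=C carries two identical methyl groups, so it is achiral and exists in one form; the sole stereocentre of the route (C2 of keto ester 6) is racemic, enolisable and erased in step 3.

Remark on material: phloroglucinol is often supplied as the dihydrate; the anhydrous grade is assumed (or the dihydrate dried at 110 °C in vacuo), because water would divert the ketene to the β-keto acid and on to decarboxylation.

Step 1
Reactants: 1 4-(benzyloxy)benzoic acid
Product: 2 4-(benzyloxy)benzoyl chloride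
Conditions: (COCl)2 (1.3 equiv), DMF (cat.), CH2Cl2, 0 °C → rt; evaporate, use crude
Reagents that add atoms: oxalyl chloride, O=C(Cl)C(=O)Cl
Why: DMF-catalysed acid chloride formation (Vilsmeier-type activation) is a routine acyl activation whose by-products are gases and which does not touch the benzyl aryl ether.

Step 2
Reactants: 2 4-(benzyloxy)benzoyl chloride; 3 ethyl methoxyacetate
Product: 6 (±)-ethyl 3-[4-(benzyloxy)phenyl]-2-methoxy-3-oxopropanoate, via lithium enolate of ethyl methoxyacetate 4 (not isolated), via lithium enolate of the keto ester 5 (not isolated)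
Conditions: LDA (2.1 equiv), 3 (2.1 equiv), THF, −78 °C; add 2 (1.0 equiv) in THF, −78 → −40 °C; 1 M HCl quench
Reagents that add atoms: none
Why: Crossed Claisen-type C-acylation of a preformed lithium ester enolate by a non-enolisable aroyl chloride should be clean at −78 °C because self-condensation of 4 is slow there and the second equivalent of 4 deprotonates the acidic C2–H of the product as it forms (giving 5), which blocks a second acylation; the new C2 centre is formed racemic, is enolisable and disappears in step 3.

Step 3
Reactants: 6 (±)-ethyl 3-[4-(benzyloxy)phenyl]-2-methoxy-3-oxopropanoate; 7 phloroglucinol (anhydrous)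
Product: 11 4'-benzyloxy-5,7-dihydroxy-3-methoxyflavone, via aroyl(methoxy)ketene 8 (not isolated), via 2-methoxy-1,3-diketone 9 (not isolated), via cyclic hemiketal 10 (not isolated)
Conditions: 6 (1.5 equiv), 7 (1.0 equiv), neat melt, N2, 240 °C (metal bath or microwave), EtOH/H2O distilled off; no acid, no base
Reagents that add atoms: none
Why: Above roughly 200 °C the enol of 6 expels ethanol in a concerted six-centre elimination to give aroyl(methoxy)ketene 8, whose ketene carbon (the future C4) is taken up by a ring carbon of 7, either directly or through O-acylation followed by thermal acyl shift, so that C4–C4a is made and 2-methoxy-1,3-diketone 9 results. A flanking phenolic oxygen of 9 then attacks the aroyl carbonyl in a 6-exo-trig closure (O1–C2) to hemiketal 10, and loss of water across C2–C3 delivers the conjugated pyran-4-one, ring C. The closest known reaction type is the Mentzer thermal chromone synthesis, which is practised neat in a bath or under microwave heating on phloroglucinol and aroylacetates, α-substituted ones included. No stereocentre remains, since the racemic carbon of 6 and the two transient centres of 10 all end as the sp2 atoms C2 and C3. The selectivity required is chromone over 4-arylcoumarin (Pechmann mode), and it is secured by leaving out acid, so that the ketone is never activated for Friedel–Crafts attack while the ester terminus becomes the much more electrophilic ketene and therefore meets the carbon nucleophile first. Ring-A regiochemistry cannot arise because the three C–H and three OH positions of 7 are equivalent, a second annulation is held back by the deactivating C4 carbonyl, and the benzyl ether, unlike a prenyl ether, has no sigmatropic escape at this temperature.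

Step 4
Reactants: 11 4'-benzyloxy-5,7-dihydroxy-3-methoxyflavone
Product: 12 4'-benzyloxy-5-hydroxy-3,7-dimethoxyflavone
Conditions: MeI (1.05 equiv), K2CO3 (1.1 equiv), acetone, 40 °C
Reagents that add atoms: methyl iodide, CI
Why: Williamson ether synthesis (SN2 on methyl iodide) under weak base is selective because 7-OH, conjugated through ring A with the C4 carbonyl, is the most acidic and the only unchelated phenol of 11, whereas 5-OH is tied up in a six-membered hydrogen bond to C4=O and is neither ionised nor nucleophilic when base and methyl iodide are limited to about one equivalent.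

Step 5
Reactants: 12 4'-benzyloxy-5-hydroxy-3,7-dimethoxyflavone
Product: 13 4',5-dihydroxy-3,7-dimethoxyflavone (kumatakenin)
Conditions: H2 (1 atm), 10% Pd/C, THF–MeOH, rt
Reagents that add atoms: none
Why: Heterogeneous catalytic hydrogenolysis cleaves only the benzylic C–O bond, since the tetrasubstituted vinylogous-ester C2=C3 bond, the C4 carbonyl and the methyl ethers are inert at 1 atm and room temperature, and it is placed before prenylation because the prenyl alkene and allylic ether would not survive it.

Step 6
Reactants: 13 4',5-dihydroxy-3,7-dimethoxyflavone; 14 prenyl bromide (1-bromo-3-methylbut-2-ene)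
Product: 15 5-hydroxy-3,7-dimethoxy-4'-(3-methylbut-2-enyloxy)flavone (target)
Conditions: 14 (1.1 equiv), K2CO3 (1.2 equiv), acetone, rt → 40 °C
Reagents that add atoms: none
Why: Williamson ether synthesis at the primary allylic carbon (SN2) picks out the free 4'-phenoxide, while the hydrogen-bonded 5-OH stays protonated under K2CO3 with only a slight excess of bromide, and the mild temperature lies far below the threshold for aromatic Claisen rearrangement of the new aryl prenyl ether.

Compound list
1 | 4-(benzyloxy)benzoic acid | O=C(O)c1ccc(OCc2ccccc2)cc1 | starting material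
2 | 4-(benzyloxy)benzoyl chloride | O=C(Cl)c1ccc(OCc2ccccc2)cc1 | intermediate
3 | ethyl methoxyacetate | COCC(=O)OCC | starting material
4 | lithium enolate of ethyl methoxyacetate (not isolated; enolate geometry without consequence) | [Li+].CCOC([O-])=COC | intermediate
5 | lithium enolate of ethyl 3-[4-(benzyloxy)phenyl]-2-methoxy-3-oxopropanoate (not isolated) | [Li+].CCOC(=O)C(OC)=C([O-])c1ccc(OCc2ccccc2)cc1 | intermediate
6 | (±)-ethyl 3-[4-(benzyloxy)phenyl]-2-methoxy-3-oxopropanoate (racemic, enolisable C2) | CCOC(=O)C(OC)C(=O)c1ccc(OCc2ccccc2)cc1 | intermediate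
7 | phloroglucinol (benzene-1,3,5-triol, anhydrous) | Oc1cc(O)cc(O)c1 | starting material
8 | [4-(benzyloxy)benzoyl](methoxy)ketene (not isolated) | COC(=C=O)C(=O)c1ccc(OCc2ccccc2)cc1 | intermediate
9 | 1-[4-(benzyloxy)phenyl]-2-methoxy-3-(2,4,6-trihydroxyphenyl)propane-1,3-dione (racemic, not isolated) | COC(C(=O)c1ccc(OCc2ccccc2)cc1)C(=O)c1c(O)cc(O)cc1O | intermediate
10 | 2-[4-(benzyloxy)phenyl]-2,5,7-trihydroxy-3-methoxychroman-4-one (transient diastereomer mixture, not isolated) | COC1C(=O)c2c(O)cc(O)cc2OC1(O)c1ccc(OCc2ccccc2)cc1 | intermediate
11 | 4'-benzyloxy-5,7-dihydroxy-3-methoxyflavone | COc1c(-c2ccc(OCc3ccccc3)cc2)oc2cc(O)cc(O)c2c1=O | intermediate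
12 | 4'-benzyloxy-5-hydroxy-3,7-dimethoxyflavone | COc1cc(O)c2c(=O)c(OC)c(-c3ccc(OCc4ccccc4)cc3)oc2c1 | intermediate
13 | 4',5-dihydroxy-3,7-dimethoxyflavone (kumatakenin) | COc1cc(O)c2c(=O)c(OC)c(-c3ccc(O)cc3)oc2c1 | intermediate
14 | prenyl bromide (1-bromo-3-methylbut-2-ene) | CC(C)=CCBr | starting material
15 | 5-hydroxy-3,7-dimethoxy-2-{4-[(3-methylbut-2-en-1-yl)oxy]phenyl}-4H-chromen-4-one (achiral) | COc1cc(O)c2c(=O)c(OC)c(-c3ccc(OCC=C(C)C)cc3)oc2c1 | target

Total step count: 6
Longest linear sequence: 6 steps (1 → 2 → 6 → 11 → 12 → 13 → 15)

Steps most likely to fail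

Step 3. Three processes may intervene:
- Thermal decay of the keto ester (decarboxylation after adventitious hydrolysis, or ketene dimerisation) may outrun C-acylation.
- The reaction may leak into the coumarin-forming mode.
- Benzyl may be transferred to the electron-rich ring in the hot phenolic melt.

The fallback gives up the ketene and builds ring C from an aryl ketone. It sets out from 7 and 1 and comes back at 11. Hoesch acylation of 7 with methoxyacetonitrile (ZnCl2, dry HCl, Et2O, 0 °C) should precipitate the ketiminium chloride F1. Boiling water hydrolyses this to 2-methoxy-1-(2,4,6-trihydroxyphenyl)ethanone F2. Acid 1 with DCC (0.5 equiv, CH2Cl2) gives 4-(benzyloxy)benzoic anhydride F3. Allan–Robinson condensation of F2 with F3 (Et3N, 160–170 °C) proceeds by O-aroylation, acyl shift to the methoxy-bearing carbon and cyclodehydration. It should give the flavone as its 7-O-[4-(benzyloxy)benzoyl] ester F4. Brief KOH/EtOH reflux followed by acidification frees 11.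

Step 2. Self-condensation of the alkoxy ester enolate, O-acylation to an enol ester, or capture of the acid chloride by diisopropylamine may erode the C-acylation.

The fallback installs the methoxy group after the keto ester has been made. It sets out from 2 and comes back at 6. Decarboxylative acylation of potassium ethyl malonate with 2 (MgCl2, Et3N, MeCN) passes through the acylmalonic half-ester F5. This loses CO2 on acid work-up to give ethyl 3-[4-(benzyloxy)phenyl]-3-oxopropanoate F6. Regitz diazo transfer (p-acetamidobenzenesulfonyl azide, Et3N, MeCN) gives the α-diazo-β-keto ester F7. Rhodium-carbenoid O–H insertion into methanol (Rh2(OAc)4 cat., MeOH, CH2Cl2, reflux) then returns 6.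

Step 4. Discrimination between the two ring-A hydroxyls may break down, so that methylation runs on to the chelated 5-OH or stops short and leaves a mixture.

The fallback turns over-methylation into the plan. It sets out from 11 and comes back at 13, bypassing 12 and step 5. Exhaustive methylation (excess MeI, K2CO3, DMF, 60 °C) gives 4'-benzyloxy-3,5,7-trimethoxyflavone F8. BCl3 with pentamethylbenzene as cation scavenger (CH2Cl2, −78 → 0 °C) should then cleave two groups in one operation: the 5-O-methyl group, activated by six-membered boron chelation to C4=O, and the aryl benzyl ether. The less well chelated 3-OMe and the remote 7-OMe should stay.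

Further compounds
F1 | step 3 | 2-methoxy-1-(2,4,6-trihydroxyphenyl)ethan-1-iminium chloride | COCC(=[NH2+])c1c(O)cc(O)cc1O.[Cl-]
F2 | step 3 | 2-methoxy-1-(2,4,6-trihydroxyphenyl)ethanone | COCC(=O)c1c(O)cc(O)cc1O
F3 | step 3 | 4-(benzyloxy)benzoic anhydride | O=C(OC(=O)c1ccc(OCc2ccccc2)cc1)c1ccc(OCc2ccccc2)cc1
F4 | step 3 | 4'-benzyloxy-7-[4-(benzyloxy)benzoyloxy]-5-hydroxy-3-methoxyflavone | COc1c(-c2ccc(OCc3ccccc3)cc2)oc2cc(OC(=O)c3ccc(OCc4ccccc4)cc3)cc(O)c2c1=O
F5 | step 2 | 2-[4-(benzyloxy)benzoyl]malonic acid monoethyl ester (racemic, transient) | CCOC(=O)C(C(=O)O)C(=O)c1ccc(OCc2ccccc2)cc1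
F6 | step 2 | ethyl 3-[4-(benzyloxy)phenyl]-3-oxopropanoate | CCOC(=O)CC(=O)c1ccc(OCc2ccccc2)cc1
F7 | step 2 | ethyl 3-[4-(benzyloxy)phenyl]-2-diazo-3-oxopropanoate | CCOC(=O)C(=[N+]=[N-])C(=O)c1ccc(OCc2ccccc2)cc1
F8 | step 4 | 4'-benzyloxy-3,5,7-trimethoxyflavone | COc1cc(OC)c2c(=O)c(OC)c(-c3ccc(OCc4ccccc4)cc3)oc2c1
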